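**Retrosynthetic overview**
1. Endgame: the target comes from the tricyclic ynenal 33 by Z-selective semireduction of C3≡C4 and by NaBH4 (C16 aldehyde to CH2OH, C17=C18 to CH–CH3).
2. Key disconnection C7–C8: 33 comes from the 13-membered β-keto macrolactone 32. A transannular vinylogous aldol addition contracts the 13-ring to the 10-membered carbocycle (C1–C10) and the γ-lactone (C7, C8, C17, C19, O) in one operation.
3. Enabling feature: the oxygenated C16 on C5. As an aldehyde it makes the C7 methylene the γ-carbon of the enal C16=O/C5=C6. The lactone chain C7–O–C19–C17–C8 holds C7 five atoms from the C8 ketone, whose face is ruled by the C9 acetoxy centre.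
4. 32 comes from ring-closing alkyne metathesis (C3≡C4), preceded by Roskamp union (C8–C17) of aldehyde 26 with diazo ester 8 (made from but-2-yne-1,4-diol).
5. 26 comes from p-cresol by dearomatisation, asymmetric Stetter desymmetrisation, C1 alkylation/aldol and SmI2 opening. Ring order: six-ring plus temporary tetrahydrofuranone (step 8), oxirane (21), 13-ring (23), 10-ring and γ-lactone together (26).

Key step: step 26

Assumption: but-2-ynal (17) and propyne (4) are bought. Briarane numbering (C1–C20) is used for all intermediates; α is the six-ring face with H-10 and the C14 oxygen, β the face with the C15 methyl.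

**Step 1**
Reactants: 1 but-2-yne-1,4-diol
Product: 2 4-(tert-butyldimethylsilyloxy)but-2-yn-1-ol
Conditions: NaH (1 equiv), THF, 0 °C; TBSCl
Reagents that add atoms: TBSCl, CC(C)(C)[Si](C)(C)Cl
Why: O-silylation of the sparingly soluble monosodium alkoxide stops at the monosilyl ether and so tells the future C16 oxygen from the future C7 oxygen.

**Step 2**
Reactants: 2 4-(tert-butyldimethylsilyloxy)but-2-yn-1-ol
Product: 3 (Z)-4-(tert-butyldimethylsilyloxy)-3-iodobut-2-en-1-ol
Conditions: Red-Al, THF, 0 °C; I2, −78 °C
Reagents that add atoms: iodine, II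
Why: Hydroxyl-directed trans-hydroalumination puts aluminium on the alkyne carbon remote from the free OH, and iodinolysis with retention leaves CH2OH (C7) and iodine (site of C4) cis on C5=C6.

**Step 3**
Reactants: 3 (Z)-4-(tert-butyldimethylsilyloxy)-3-iodobut-2-en-1-ol; 4 propyne
Product: 5 (E)-3-[(tert-butyldimethylsilyloxy)methyl]hex-2-en-4-yn-1-ol (CH2OH cis to the alkynyl group)
Conditions: PdCl2(PPh3)2, CuI, Et3N, THF, 23 °C
Reagents that add atoms: none
Why: Sonogashira coupling of an alkenyl iodide proceeds with retention of the alkene geometry, and it is placed here so that no Pd(0) ever meets the later allyl β-keto ester.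

**Step 4**
Reactants: 5 (E)-3-[(tert-butyldimethylsilyloxy)methyl]hex-2-en-4-yn-1-ol; 6 ethyl 2-methyl-3-oxobutanoate
Product: 7 2-methyl-3-oxobutanoate of alcohol 5 (racemic at the α-carbon)
Conditions: DMAP (cat.), toluene, reflux, 4 Å MS
Reagents that add atoms: none
Why: DMAP-catalysed transesterification of an enolisable β-keto ester (acylketene pathway) is driven by removal of ethanol.

**Step 5**
Reactants: 7 2-methyl-3-oxobutanoate of alcohol 5
Product: 8 2-diazopropanoate of alcohol 5
Conditions: p-ABSA, DBU, MeCN, 0 → 23 °C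
Reagents that add atoms: 4-acetamidobenzenesulfonyl azide (p-ABSA), CC(=O)Nc1ccc(cc1)S(=O)(=O)N=[N+]=[N-]
Why: Deacylative Regitz diazo transfer: the α-methyl β-keto ester takes up the diazo group and loses its acetyl group to the sulfonamide.

**Step 6**
Reactants: 9 4-methylphenol (p-cresol); 10 ethane-1,2-diol
Product: 11 4-(2-hydroxyethoxy)-4-methylcyclohexa-2,5-dien-1-one (achiral)
Conditions: PhI(OAc)2, ethane-1,2-diol/CH2Cl2, 0 °C
Reagents that add atoms: none
Why: Hypervalent-iodine oxidative dearomatisation: the glycol traps the activated phenol at the para carbon, which becomes C11 with its methyl group and a temporary oxygen.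

**Step 7**
Reactants: 11 4-(2-hydroxyethoxy)-4-methylcyclohexa-2,5-dien-1-one
Product: 12 2-[(1-methyl-4-oxocyclohexa-2,5-dien-1-yl)oxy]acetaldehyde
Conditions: Dess–Martin periodinane, CH2Cl2, 23 °C
Reagents that add atoms: none
Why: Dess–Martin oxidation turns the primary alcohol into the aldehyde under neutral conditions that leave the dienone alone.

**Step 8**
Reactants: 12 2-[(1-methyl-4-oxocyclohexa-2,5-dien-1-yl)oxy]acetaldehyde
Product: 13 cis-fused 7a-methyl-3a,7a-dihydrobenzofuran-3,5(2H,4H)-dione (H-10 and the C11 methyl α; C9 and the ether oxygen β)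
Conditions: chiral aminoindanol-derived triazolium tetrafluoroborate (10 mol %, the enantiomer that gives 13), KHMDS (10 mol %), toluene, 23 °C
Reagents that add atoms: none
Why: Asymmetric intramolecular Stetter reaction: the Breslow intermediate adds 5-exo to one of the two enantiotopic enone β-carbons, the tether enforces the cis fusion, and the catalyst sets C10 (and the temporary C11 centre).

**Step 9**
Reactants: 13 cis-fused bicyclic dione
Product: 14 9-hydroxy enone (C9-OH on the concave face, cis to C1 on the five-membered ring)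
Conditions: NaBH4, CH2Cl2–MeOH, −78 °C
Reagents that add atoms: none
Why: The saturated α-alkoxy ketone is reduced faster than the conjugated enone, and hydride attack from the convex face of the cis-bicycle sets C9.

**Step 10**
Reactants: 14 9-hydroxy enone
Product: 15 9-O-TBS enone
Conditions: TBSOTf, 2,6-lutidine, CH2Cl2, 0 °C
Reagents that add atoms: TBSOTf, CC(C)(C)[Si](C)(C)OS(=O)(=O)C(F)(F)F
Why: Silylation with the triflate covers the hindered secondary alcohol before the two enolate steps.

**Step 11**
Reactants: 15 9-O-TBS enone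
Product: 16 1-methyl enone (C1 methyl α, on the convex face)
Conditions: LDA, THF, −78 °C; MeI
Reagents that add atoms: iodomethane, CI
Why: Kinetic α′-deprotonation of the enone (C1 is the only enolisable carbon) and methylation from the convex face; this centre becomes planar again in step 12.

**Step 12**
Reactants: 16 1-methyl enone; 17 but-2-ynal
Product: 18 aldol adduct (C1 quaternary with methyl β and C2 α; C2 carbinol as a mixture of epimers)
Conditions: LDA, THF, −78 → −40 °C; 17, −78 °C; AcOH quench at −78 °C
Reagents that add atoms: none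
Why: Aldol addition of the tetrasubstituted cross-conjugated enolate: the aldehyde comes from the convex α face, away from the tetrahydrofuran ring and its silyl ether, which sets C1 with C2 trans to C9.

**Step 13**
Reactants: 18 aldol adduct
Product: 19 2-oxo compound (non-enolisable 1,3-diketone with an alkynyl ketone at C2)
Conditions: Dess–Martin periodinane, NaHCO3, CH2Cl2, 0 °C
Reagents that add atoms: none
Why: Dess–Martin oxidation erases the uncontrolled C2 carbinol so that it can be reset under reagent control.

**Step 14**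
Reactants: 19 2-oxo compound
Product: 20 propargylic alcohol (C2 configured as in the target)
Conditions: RuCl[(S,S)-TsDPEN](p-cymene) (2 mol %), i-PrOH, 23 °C
Reagents that add atoms: none
Why: Noyori asymmetric transfer hydrogenation reduces alkynyl ketones much faster than the hindered enone carbonyl, and the (S,S)-catalyst, which treats the alkyne as the π-substituent, should set C2 under reagent control.

**Step 15**
Reactants: 20 propargylic alcohol
Product: 21 monocyclic β,γ-enone (C14 ketone, C11=C12, free C8-OH, 9-O-TBS, free C2-OH)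
Conditions: SmI2 (2.5 equiv), THF–HMPA, −78 °C; AcOH at −78 °C
Reagents that add atoms: none
Why: Vinylogous form of the SmI2 α-deoxygenation of ketones: two-electron reduction of the enone places charge on C12, the C11–O bond leaves by β-elimination, and kinetic protonation of the dienolate at C13 gives the C11=C12 alkene.

**Step 16**
Reactants: 21 monocyclic β,γ-enone
Product: 23 2,9,14-triol with 8-O-TBS (14-OH α), via 9-O-TBS triol 22 (not isolated)
Conditions: Et2BOMe, THF–MeOH, −78 °C; NaBH4; then K2CO3, MeOH, 23 °C
Reagents that add atoms: none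
Why: Narasaka–Prasad reduction: external hydride attacks the C2-O/C14=O boron chelate anti to the axial C10 and gives the 2,14-syn diol (sets C14), after which the basic work-up moves the TBS group from O9 to the primary O8 by 1,2-silyl migration.

**Step 17**
Reactants: 23 2,9,14-triol with 8-O-TBS
Product: 24 2,9,14-triacetate with 8-O-TBS
Conditions: Ac2O, pyridine, DMAP, CH2Cl2, 23 → 40 °C
Reagents that add atoms: acetic anhydride, CC(=O)OC(C)=O
Why: DMAP-catalysed acetylation installs all three acetates of the target at once, after the last strong base and the last hydride that could attack them.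

**Step 18**
Reactants: 24 2,9,14-triacetate with 8-O-TBS
Product: 25 primary C8 alcohol triacetate
Conditions: HF·pyridine, pyridine, THF, 0 °C
Reagents that add atoms: none
Why: Acidic fluoride cleaves the primary silyl ether without forming an alkoxide, so the 9-acetate should not move to O8.

**Step 19**
Reactants: 25 primary C8 alcohol triacetate
Product: 26 C8 aldehyde triacetate (α-acetoxy aldehyde, used at once)
Conditions: Dess–Martin periodinane, NaHCO3, CH2Cl2, 0 °C
Reagents that add atoms: none
Why: Buffered Dess–Martin oxidation gives the α-acetoxy aldehyde without epimerising C9.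

**Step 20**
Reactants: 26 C8 aldehyde triacetate; 8 2-diazopropanoate of alcohol 5
Product: 27 allyl β-keto ester (C8 ketone, C17-H/CH3 as a mixture, two methyl-capped alkynes)
Conditions: Sc(OTf)3/N,N′-dioxide ligand (5 mol %), CH2Cl2, −20 °C
Reagents that add atoms: none
Why: Roskamp reaction with an α-alkyl diazo ester (addition to the aldehyde, 1,2-hydride shift, loss of N2) forms C8–C17 without any alkoxide stage, so the 9-acetate stays in place.

**Step 21**
Reactants: 27 allyl β-keto ester
Product: 28 11α,12α-epoxide of 27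
Conditions: mCPBA (1.05 equiv), NaHCO3, CH2Cl2, −10 °C
Reagents that add atoms: mCPBA, OOC(=O)c1cccc(Cl)c1
Why: Prilezhaev epoxidation of the only electron-rich alkene; the peracid should come from the α face because the β face is closed by the axial C15 methyl and by the C9 chain on C10, which sets C11 and C12.

**Step 22**
Reactants: 28 11α,12α-epoxide
Product: 29 17-phenylthio β-keto ester (C17 quaternary, both epimers)
Conditions: N-(phenylthio)succinimide, Et3N, CH2Cl2, 0 °C
Reagents that add atoms: N-(phenylthio)succinimide, O=C1CCC(=O)N1Sc1ccccc1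
Why: α-Sulfenylation of the β-keto ester enolate removes the only strongly acidic C–H and the only soft carbon nucleophile of the molecule before steps 23 and 26.

**Step 23**
Reactants: 29 17-phenylthio β-keto ester
Product: 30 13-membered enyne macrolactone (ring C1, C2, C3≡C4, C5=C6, C7, O, C19, C17, C8, C9, C10)
Conditions: [Mo(≡CC6H4OMe-4)(OSiPh3)3] (5–10 mol %), 5 Å MS, toluene (2 mM), 23 → 60 °C
Reagents that add atoms: none
Why: Ring-closing alkyne metathesis of two methyl-capped alkynes is driven by uptake of but-2-yne in the sieves, tolerates esters, ketones and thioethers, and is known to give macrocyclic 1,3-enynes.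

**Step 24**
Reactants: 30 13-membered enyne macrolactone
Product: 31 C16 allylic alcohol
Conditions: Et3N·3HF, THF, 23 °C
Reagents that add atoms: none
Why: This mild fluoride source cleaves the primary allylic silyl ether and does not open trisubstituted epoxides at room temperature.

**Step 25**
Reactants: 31 C16 allylic alcohol
Product: 32 macrocyclic ynenal (C16 aldehyde, C7H2, C8 ketone)
Conditions: MnO2, CH2Cl2, 23 °C
Reagents that add atoms: none
Why: MnO2 oxidises only the allylic alcohol and leaves the sulfide untouched.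

**Step 26**
Reactants: 32 macrocyclic ynenal
Product: 33 tricyclic ynenal (10-membered carbocycle and γ-lactone; 8-OH; H-7 trans to 8-OH; C17 epimers)
Conditions: DBU (0.3 equiv), 4 Å MS, toluene (5 mM), 0 → 23 °C; AcOH quench
Reagents that add atoms: none
Why: Proposed new method: DBU removes one of the two C7 protons (γ to the C16 aldehyde through C5=C6 and α to the lactone oxygen), the cross-conjugated dienolate attacks the C8 ketone through C7, and proton return to O8 restores the C5=C6–C16 enal; the closest known reaction types are the direct amine-base vinylogous aldol addition of γ-enolisable enals and butenolides to activated ketones and the transannular aldol reaction of macrocyclic dicarbonyl compounds. The γ-lactone closes 5-(enolexo)-exo-trig over C7–O–C19–C17–C8, and because both carbons belong to the 13-membered ring the same bond contracts it transannularly to the 10-membered carbocycle C1–C10, so no medium ring has to be closed from an open chain. C8 is controlled by the C9 acetoxy centre (polar Felkin–Anh, C7 arrives anti to the C9–O bond, metal-free base and hence no chelate), which gives the 8-OH/9-OAc relation of the target. C7 is controlled by the ring: C6 takes the lactone face opposite to C9 (trans fusion), and because the addition is reversible the less strained trans-fused isomer should accumulate, while the ring keeps C4 and C7 cis on C5–C6 as long as this bond is single in the dienolate. The step needs attack of C7 on C8 rather than Michael addition of C17 to C6, attack through C5 or C3, or loss of the 2-acetate; this is secured by the quaternary C17 (no acidic H, no carbon nucleophile, more electrophilic ketone), by the five-membered transition state that is open only to C7, and by keeping C3–C4 as an alkyne, so that expulsion of the C2 acetate would need a cyclic butatriene.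

**Step 27**
Reactants: 33 tricyclic ynenal
Product: 35 α-methylene-γ-lactone (C17=C18H2), via sulfoxide 34 (not isolated)
Conditions: mCPBA (1.0 equiv), CH2Cl2, −78 °C; then CaCO3, toluene, 70 °C
Reagents that add atoms: mCPBA, OOC(=O)c1cccc(Cl)c1 (its oxygen is carried by intermediate 34 only)
Why: Sulfide oxidation at −78 °C is far faster than any alkene oxidation, and thermal syn-elimination of the tertiary sulfoxide can use only the C18 hydrogens, so both C17 epimers converge on one alkene.

**Step 28**
Reactants: 35 α-methylene-γ-lactone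
Product: 36 3,4-didehydro target (C16H2OH, C17-H with the C18 methyl cis to 8-OH, C3≡C4)
Conditions: NaBH4, MeOH–THF, −20 → 0 °C
Reagents that add atoms: none
Why: NaBH4 reduces the aldehyde 1,2 and the α-methylene-γ-lactone 1,4 (both known), and the lactone enolate is protonated anti to the pseudo-axial C8 oxygen, as in electrophile capture by β-oxy-γ-lactone enolates, which sets C17 in what is also the more stable arrangement (methyl trans to C9).

**Step 29**
Reactants: 36 3,4-didehydro target
Product: 37 CNP0296793.1 (target)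
Conditions: Zn(Cu/Ag), MeOH–H2O, 35 °C
Reagents that add atoms: none
Why: Semireduction of a conjugated enyne on activated zinc delivers two hydrogens syn and gives the (3Z)-alkene, while the isolated functions (epoxide, esters, C5=C6) are not touched.

**Compound list**
1 | but-2-yne-1,4-diol | OCC#CCO | starting material
2 | 4-(tert-butyldimethylsilyloxy)but-2-yn-1-ol | OCC#CCO[Si](C)(C)C(C)(C)C | intermediate
3 | (Z)-4-(tert-butyldimethylsilyloxy)-3-iodobut-2-en-1-ol | OC/C=C(CO[Si](C)(C)C(C)(C)C)\I | intermediate
4 | propyne | CC#C | starting material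
5 | (E)-3-[(tert-butyldimethylsilyloxy)methyl]hex-2-en-4-yn-1-ol | OC/C=C(CO[Si](C)(C)C(C)(C)C)\C#CC | intermediate
6 | ethyl 2-methyl-3-oxobutanoate | CCOC(=O)C(C)C(C)=O | starting material
7 | 2-methyl-3-oxobutanoate of 5 | CC(=O)C(C)C(=O)OC/C=C(CO[Si](C)(C)C(C)(C)C)\C#CC | intermediate
8 | 2-diazopropanoate of 5 | CC(=[N+]=[N-])C(=O)OC/C=C(CO[Si](C)(C)C(C)(C)C)\C#CC | intermediate
9 | 4-methylphenol | Cc1ccc(O)cc1 | starting material
10 | ethane-1,2-diol | OCCO | starting material
11 | 4-(2-hydroxyethoxy)-4-methylcyclohexa-2,5-dien-1-one | CC1(OCCO)C=CC(=O)C=C1 | intermediate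
12 | 2-[(1-methyl-4-oxocyclohexa-2,5-dien-1-yl)oxy]acetaldehyde | CC1(OCC=O)C=CC(=O)C=C1 | intermediate
13 | cis-fused 7a-methyl-3a,7a-dihydrobenzofuran-3,5(2H,4H)-dione | O=C1C=C[C@]2(C)OCC(=O)[C@@H]2C1 | intermediate
14 | 9-hydroxy enone (OH on the concave face) | O=C1C=C[C@]2(C)OC[C@H](O)[C@@H]2C1 | intermediate
15 | 9-O-TBS enone | O=C1C=C[C@]2(C)OC[C@H](O[Si](C)(C)C(C)(C)C)[C@@H]2C1 | intermediate
16 | 1-methyl enone (methyl α) | O=C1C=C[C@]2(C)OC[C@H](O[Si](C)(C)C(C)(C)C)[C@@H]2[C@H]1C | intermediate
17 | but-2-ynal | CC#CC=O | starting material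
18 | aldol adduct (C1 set, C2 epimers) | O=C1C=C[C@]2(C)OC[C@H](O[Si](C)(C)C(C)(C)C)[C@@H]2[C@@]1(C)C(O)C#CC | intermediate
19 | 2-oxo compound (alkynyl ketone) | O=C1C=C[C@]2(C)OC[C@H](O[Si](C)(C)C(C)(C)C)[C@@H]2[C@@]1(C)C(=O)C#CC | intermediate
20 | propargylic alcohol (C2 set) | O=C1C=C[C@]2(C)OC[C@H](O[Si](C)(C)C(C)(C)C)[C@@H]2[C@@]1(C)[C@H](O)C#CC | intermediate
21 | monocyclic β,γ-enone with free C8-OH | O=C1CC=C(C)[C@H]([C@@H](O[Si](C)(C)C(C)(C)C)CO)[C@@]1(C)[C@H](O)C#CC | intermediate
22 | 9-O-TBS triol (2,8,14-OH) | O[C@H]1CC=C(C)[C@H]([C@@H](O[Si](C)(C)C(C)(C)C)CO)[C@@]1(C)[C@H](O)C#CC | intermediate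
23 | 8-O-TBS triol (2,9,14-OH) | O[C@H]1CC=C(C)[C@H]([C@@H](O)CO[Si](C)(C)C(C)(C)C)[C@@]1(C)[C@H](O)C#CC | intermediate
24 | 2,9,14-triacetate with 8-O-TBS | CC(=O)O[C@H]1CC=C(C)[C@H]([C@@H](OC(C)=O)CO[Si](C)(C)C(C)(C)C)[C@@]1(C)[C@H](OC(C)=O)C#CC | intermediate
25 | C8 alcohol triacetate | CC(=O)O[C@H]1CC=C(C)[C@H]([C@@H](OC(C)=O)CO)[C@@]1(C)[C@H](OC(C)=O)C#CC | intermediate
26 | C8 aldehyde triacetate | CC(=O)O[C@H]1CC=C(C)[C@H]([C@@H](OC(C)=O)C=O)[C@@]1(C)[C@H](OC(C)=O)C#CC | intermediate
27 | allyl β-keto ester (C17 epimers) | CC(=O)O[C@H]1CC=C(C)[C@H]([C@@H](OC(C)=O)C(=O)C(C)C(=O)OC/C=C(CO[Si](C)(C)C(C)(C)C)\C#CC)[C@@]1(C)[C@H](OC(C)=O)C#CC | intermediate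
28 | 11α,12α-epoxide of 27 | CC(=O)O[C@H]1C[C@H]2O[C@@]2(C)[C@H]([C@@H](OC(C)=O)C(=O)C(C)C(=O)OC/C=C(CO[Si](C)(C)C(C)(C)C)\C#CC)[C@@]1(C)[C@H](OC(C)=O)C#CC | intermediate
29 | 17-phenylthio β-keto ester (C17 epimers) | CC(=O)O[C@H]1C[C@H]2O[C@@]2(C)[C@H]([C@@H](OC(C)=O)C(=O)C(C)(Sc3ccccc3)C(=O)OC/C=C(CO[Si](C)(C)C(C)(C)C)\C#CC)[C@@]1(C)[C@H](OC(C)=O)C#CC | intermediate
30 | 13-membered enyne macrolactone, 16-O-TBS | CC(=O)O[C@H]1C[C@H]2O[C@@]2(C)[C@@H]2[C@@H](OC(C)=O)C(=O)C(C)(Sc3ccccc3)C(=O)OC/C=C(CO[Si](C)(C)C(C)(C)C)\C#C[C@@H](OC(C)=O)[C@@]12C | intermediate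
31 | macrolactone with C16 alcohol | CC(=O)O[C@H]1C[C@H]2O[C@@]2(C)[C@@H]2[C@@H](OC(C)=O)C(=O)C(C)(Sc3ccccc3)C(=O)OC/C=C(CO)\C#C[C@@H](OC(C)=O)[C@@]12C | intermediate
32 | macrocyclic ynenal | CC(=O)O[C@H]1C[C@H]2O[C@@]2(C)[C@@H]2[C@@H](OC(C)=O)C(=O)C(C)(Sc3ccccc3)C(=O)OC/C=C(C=O)\C#C[C@@H](OC(C)=O)[C@@]12C | intermediate
33 | tricyclic ynenal (C7, C8 set; C17 epimers) | CC(=O)O[C@H]1C[C@H]2O[C@@]2(C)[C@@H]2[C@@H](OC(C)=O)[C@@]3(O)[C@H](/C=C(C=O)\C#C[C@@H](OC(C)=O)[C@@]12C)OC(=O)C3(C)Sc4ccccc4 | intermediate
34 | sulfoxide of 33 | CC(=O)O[C@H]1C[C@H]2O[C@@]2(C)[C@@H]2[C@@H](OC(C)=O)[C@@]3(O)[C@H](/C=C(C=O)\C#C[C@@H](OC(C)=O)[C@@]12C)OC(=O)C3(C)S(=O)c4ccccc4 | intermediate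
35 | α-methylene-γ-lactone | CC(=O)O[C@H]1C[C@H]2O[C@@]2(C)[C@@H]2[C@@H](OC(C)=O)[C@@]3(O)[C@H](/C=C(C=O)\C#C[C@@H](OC(C)=O)[C@@]12C)OC(=O)C3=C | intermediate
36 | 3,4-didehydro target | CC(=O)O[C@H]1C[C@H]2O[C@@]2(C)[C@@H]2[C@@H](OC(C)=O)[C@@]3(O)[C@H](/C=C(CO)\C#C[C@@H](OC(C)=O)[C@@]12C)OC(=O)[C@@H]3C | intermediate
37 | CNP0296793.1 | CC(=O)O[C@H]1C[C@H]2O[C@@]2(C)[C@@H]2[C@@H](OC(C)=O)[C@@]3(O)[C@H](/C=C(CO)\C=C/[C@@H](OC(C)=O)[C@@]12C)OC(=O)[C@@H]3C | target

**Step count**
Total step count: 29. Longest linear sequence: 24 steps (steps 6–29). Steps 1–5 build the side arm.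

**Steps most likely to fail**

1. Step 26.
   - What may go wrong: the aldol equilibrium may stay on the side of the macrolactone (retro-aldol). Slow enolisation of the C8 ketone towards C9 may erode that centre, or the ring fusion may form with the wrong sense.
   - Fallback: it sets out from 32 and uses the known vinylogous Mukaiyama aldol reaction under kinetic, irreversible conditions.
   - Course: soft enolisation with TESOTf/Et3N (CH2Cl2, −78 °C) gives the 1-acyloxy-4-(triethylsilyloxy)diene F1. A catalytic amount of tetrabutylammonium difluorotriphenylsilicate (THF, −78 °C) releases the dienolate, and silyl transfer traps the aldolate as the 8-O-triethylsilyl ether of 33 F2.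
   - Return: Et3N·3HF frees the tertiary alcohol, and the route is rejoined at 33.

2. Step 15.
   - What may go wrong: the C12 organosamarium may be protonated before the ether oxygen leaves (plain 1,4-reduction). The new double bond may also drift back into conjugation with the C14 ketone.
   - Fallback: it sets out from 20 and replaces electron transfer by a boron-based elimination.
   - Course: copper-catalysed conjugate borylation (B2pin2, CuCl, DPEphos, NaOt-Bu, MeOH, THF) from the convex α face gives the 12α-pinacolboryl ketone F3. In F3 the C12–B and C11–O bonds are antiperiplanar.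
   - Return: formation of the boron ate complex (LiOMe, THF, low temperature, AcOH quench) triggers anti-elimination of the β-alkoxyboronate, and the route is rejoined at 21.

3. Step 21.
   - What may go wrong: facial selectivity may be poor, or the peracid may attack from the β face.
   - Fallback: it sets out from 27 and inverts the facial outcome through a halohydrin.
   - Course: NBS in aqueous DME forms the bromonium ion on the same face that the peracid prefers. Water opens it at the tertiary C11 from the opposite face and gives the 12β-bromo-11α-hydroxy compound F4.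
   - Return: Ag2O (CH2Cl2) closes the oxirane with inversion at C12, and the route is rejoined at 28.

**Further compounds**
F1 | step 26 | 1-acyloxy-4-(triethylsilyloxy)diene from 32 | CC(=O)O[C@H]1C[C@H]2O[C@@]2(C)[C@@H]2[C@@H](OC(C)=O)C(=O)C(C)(Sc3ccccc3)C(=O)OC=CC(=CO[Si](CC)(CC)CC)C#C[C@@H](OC(C)=O)[C@@]12C
F2 | step 26 | 8-O-triethylsilyl ether of 33 | CC(=O)O[C@H]1C[C@H]2O[C@@]2(C)[C@@H]2[C@@H](OC(C)=O)[C@@]3(O[Si](CC)(CC)CC)[C@H](/C=C(C=O)\C#C[C@@H](OC(C)=O)[C@@]12C)OC(=O)C3(C)Sc4ccccc4
F3 | step 15 | 12α-pinacolboryl ketone from 20 | O=C1C[C@@H](B4OC(C)(C)C(C)(C)O4)[C@]2(C)OC[C@H](O[Si](C)(C)C(C)(C)C)[C@@H]2[C@@]1(C)[C@H](O)C#CC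
F4 | step 21 | 12β-bromo-11α-hydroxy compound from 27 | CC(=O)O[C@H]1C[C@H](Br)[C@@](C)(O)[C@H]([C@@H](OC(C)=O)C(=O)C(C)C(=O)OC/C=C(CO[Si](C)(C)C(C)(C)C)\C#CC)[C@@]1(C)[C@H](OC(C)=O)C#CC
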